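**Assumptions.** Piscisoflavone A has no stereocentres, so there is no enantiomer to control. I assume 4-methoxyresorcinol (4-methoxybenzene-1,3-diol) is commercially available. Only compounds that contribute atoms to the skeleton are numbered. Bases, catalysts and solvents appear only in the conditions.

**Retrosynthesis**
- Disconnect the C3–C1′ biaryl bond (Suzuki–Miyaura). This gives 7-hydroxy-3-iodochromone and a B-ring aryl boronate.
- The pyranone ring is formed first, from 2′,4′-dihydroxyacetophenone via an enaminone and iodocyclisation.
- The B ring starts as 4-methoxyresorcinol. Its 2′- and 4′-OH groups are protected as MOM ethers, which direct lithiation to C3′ for C-prenylation. The ring is then iodinated at C1′, borylated, and coupled.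
- The MOM groups are removed in the last step.

**Step 1**
Reactants: 1 (2′,4′-dihydroxyacetophenone), 2 (DMF-DMA)
Product: 3, (E)-1-(2,4-dihydroxyphenyl)-3-(dimethylamino)prop-2-en-1-one
Conditions: DMF-DMA, toluene, 90 °C
Reagents that add atoms: DMF-DMA, CN(C)C(OC)OC
Why: The acetyl CH3 condenses with the amide acetal to give the push–pull enaminone (Bredereck-type enaminone formation). No stereocentre is formed.

**Step 2**
Reactants: 3, 4 (iodine)
Product: 5, 7-hydroxy-3-iodo-4H-chromen-4-one
Conditions: I2, CHCl3, rt
Reagents that add atoms: iodine, II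
Why: I2 iodinates the enaminone α-carbon. The 2′-OH then attacks the iminium carbon and loses HNMe2, closing the pyranone ring (iodocyclisation). The 7-OH (the original 4-OH) is untouched.

**Step 3**
Reactants: 6 (4-methoxyresorcinol), 7 (MOMCl)
Product: 8, 1,3-bis(methoxymethoxy)-4-methoxybenzene
Conditions: NaH (2.4 equiv), MOMCl (2.5 equiv), THF/DMF, 0 °C to rt
Reagents that add atoms: MOMCl, ClCOC
Why: Both phenols are alkylated to give MOM ethers (Williamson-type protection). MOM groups are stable to BuLi and to Suzuki base, and they direct lithiation.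

**Step 4**
Reactants: 8, 9 (prenyl bromide)
Product: 10, 2-(3-methylbut-2-enyl)-1,3-bis(MOM-oxy)-4-methoxybenzene
Conditions: n-BuLi, THF, 0 °C; then CuI (10 mol%), prenyl bromide, −78 °C to rt
Reagents that add atoms: prenyl bromide, CC(C)=CCBr
Why: Directed ortho-metalation occurs at the only C–H flanked by two OMOM groups, which is the future C3′. Cu-catalysed SN2 alkylation with prenyl bromide then gives the linear prenyl group (directed lithiation followed by Cu-catalysed alkylation).

**Step 5**
Reactants: 10, 11 (NIS)
Product: 12, 1-iodo-2,4-bis(MOM-oxy)-5-methoxy-3-prenylbenzene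
Conditions: NIS, MeCN, 0 °C to rt, dark
Reagents that add atoms: N-iodosuccinimide, O=C1CCC(=O)N1I
Why: Electrophilic aromatic iodination goes to C1′, which is ortho to one OMOM and para to the other. It is the most activated free position (SEAr).

**Step 6**
Reactants: 12, 13 (B2pin2)
Product: 14, the 1-Bpin analogue of 12 (2-aryl-4,4,5,5-tetramethyl-1,3,2-dioxaborolane)
Conditions: B2pin2, Pd(dppf)Cl2 (5 mol%), KOAc, dioxane, 90 °C
Reagents that add atoms: bis(pinacolato)diboron, CC1(C)OB(OC1(C)C)B1OC(C)(C)C(C)(C)O1
Why: Miyaura borylation turns the aryl iodide into the boronate. The MOM groups and the prenyl alkene are untouched.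

**Step 7**
Reactants: 5, 14
Product: 15, 7-hydroxy-2′,4′-bis(MOM-oxy)-5′-methoxy-3′-prenylisoflavone
Conditions: Pd(PPh3)4 (5 mol%), 2 M aq. Na2CO3, DME, 80 °C
Reagents that add atoms: none
Why: Suzuki–Miyaura coupling at the C3–I bond of the chromone forms the isoflavone C3–C1′ bond. Mild carbonate base keeps the free 7-OH (as phenoxide) from interfering and avoids chromone ring-opening.

**Step 8**
Reactants: 15
Product: 16, Piscisoflavone A
Conditions: 3 M HCl (aq), MeOH/THF, 40 °C
Reagents that add atoms: none (MOM is lost as CH2(OMe)2/CH2O; the new OH hydrogens come from the solvent)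
Why: Acidolysis of the two MOM acetals releases the 2′- and 4′-OH groups. The isoflavone, the 7-OH, the OMe and the prenyl group survive mild conditions, and the molecule is achiral.

**Checks performed**
- The target has a 7-OH isoflavone core. The B ring carries 2′-OH, 3′-prenyl, 4′-OH, 5′-OMe and 6′-H, which matches the SMILES.
- Atom bookkeeping was checked at each step.
- No stereocentres exist, so none can be scrambled.

**Compound list**

| No. | Name | SMILES | Role |
|---|---|---|---|
| 1 | 2′,4′-dihydroxyacetophenone | CC(=O)c1ccc(O)cc1O | starting material |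
| 2 | DMF dimethyl acetal | CN(C)C(OC)OC | starting material |
| 3 | (E)-enaminone | CN(C)/C=C/C(=O)c1ccc(O)cc1O | intermediate |
| 4 | iodine | II | starting material |
| 5 | 7-hydroxy-3-iodochromone | O=c1c(I)coc2cc(O)ccc12 | intermediate |
| 6 | 4-methoxyresorcinol | COc1ccc(O)cc1O | starting material |
| 7 | chloromethyl methyl ether | ClCOC | starting material |
| 8 | 1,3-bis(MOM-oxy)-4-methoxybenzene | COc1ccc(OCOC)cc1OCOC | intermediate |
| 9 | prenyl bromide | CC(C)=CCBr | starting material |
| 10 | prenylated bis-MOM arene | COc1ccc(OCOC)c(CC=C(C)C)c1OCOC | intermediate |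
| 11 | N-iodosuccinimide | O=C1CCC(=O)N1I | starting material |
| 12 | aryl iodide | COc1cc(I)c(OCOC)c(CC=C(C)C)c1OCOC | intermediate |
| 13 | bis(pinacolato)diboron | CC1(C)OB(OC1(C)C)B1OC(C)(C)C(C)(C)O1 | starting material |
| 14 | aryl Bpin | COc1cc(B2OC(C)(C)C(C)(C)O2)c(OCOC)c(CC=C(C)C)c1OCOC | intermediate |
| 15 | bis-MOM isoflavone | COc1cc(-c2coc3cc(O)ccc3c2=O)c(OCOC)c(CC=C(C)C)c1OCOC | intermediate |
| 16 | Piscisoflavone A | COc1cc(-c2coc3cc(O)ccc3c2=O)c(O)c(CC=C(C)C)c1O | target |

**Total steps:** 8. **Longest linear sequence:** 6 steps (6 → 8 → 10 → 12 → 14 → 15 → 16).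

**Three steps most likely to fail**
1. **Step 4 (lithiation and prenylation).** Aryllithium alkylation with prenyl bromide may give low yield or SN2′ products. Fallback: quench the aryllithium with B(OMe)3 to give the boronic acid, then do a Pd-catalysed Suzuki coupling with prenyl bromide.
2. **Step 7 (hindered Suzuki on a base-sensitive chromone with free 7-OH).** Fallback: convert aryl iodide 12 to the arylzinc reagent (i-PrMgCl·LiCl, then ZnCl2). Negishi-couple it with 7-OMOM-3-iodochromone under base-free conditions, and remove all MOM groups at the end.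
3. **Step 8 (acidic MOM removal).** The 2′-OH next to the prenyl group could cyclise to a dimethylchroman under acid. Fallback: use SEM instead of MOM on the B ring (SEM is also lithiation-compatible) and remove it with TBAF or MgBr2 under non-protic conditions.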